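The plan rests on the carbon shared by the oxetane, the tetrahydrofuran and the cyclohexene (C5). It bears the acetal CH (C7) and a CH2 (C8), and its neighbour C4 bears CH3 and the oxetane oxygen cis to C7. This pattern is what a 1,2-shift onto an epoxide leaves behind. The precursor is an achiral 1-(cyclohexenyl)cyclopropanol with the ring ketone masked as a dioxolane. Ligand-controlled epoxidation of its C4=C5 bond, followed by migration of a cyclopropane CH2 to C5, gives a spiro-cyclobutanone. That single operation sets the C5–C8 and C4–O bonds, one ring and both stereocentres. Cleavage of the cyclobutanone, isopropenylation, ring functionalisation and oxetane closure follow.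

Key step: step 7

Locants used in the names from step 7 on (not IUPAC): six-membered ring C1 (ketal/ketone carbon, finally CBr)–C2–C3–C4 (bears CH3 and O)–C5 (quaternary)–C6 (CMe2). C7 is the carbon on C5 that ends as the acetal CH, C8 is the CH2 on C5, and C9 is the O–CH that bears isopropenyl.

Assumption: in steps 7 and 10 the ligand antipode that delivers the drawn configuration is taken. Both antipodes of each ligand are accessible.

Step 1
Reactants: 1 2,2-dimethylcyclohexane-1,3-dione
Product: 2 6,6-dimethyl-1,4-dioxaspiro[4.5]decan-7-one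
Conditions: HOCH2CH2OH (1.05 equiv), p-TsOH (cat.), toluene, reflux, Dean–Stark
Reagents that add atoms: ethylene glycol, OCCO
Why: Acid-catalysed ketalisation with azeotropic water removal should stop at the monoketal, because the remaining carbonyl then sits between CMe2 and a dioxolane and is far more hindered.

Step 2
Reactants: 2 6,6-dimethyl-1,4-dioxaspiro[4.5]decan-7-one; 3 iodomethane
Product: 5 (±)-6,6,8-trimethyl-1,4-dioxaspiro[4.5]decan-7-one, via lithium enolate 4 (not isolated)
Conditions: LDA, THF, −78 °C; MeI, −78 → 0 °C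
Reagents that add atoms: iodomethane (3), CI
Why: In this kinetic enolate alkylation the ketone can enolise only towards its CH2 side (the other α-carbon is quaternary), so one regioisomer is expected, and the new stereocentre is irrelevant because step 4 makes it sp2.

Step 3
Reactants: 5 (±)-6,6,8-trimethyl-1,4-dioxaspiro[4.5]decan-7-one
Product: 6 hydrazone of 5
Conditions: N2H4·H2O (excess), Et3N, EtOH, reflux
Reagents that add atoms: hydrazine, NN
Why: Hydrazone formation with the small nucleophile hydrazine is the usual entry for hindered 2,2,6-trisubstituted cyclohexanones, and the basic medium leaves the ketal untouched.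

Step 4
Reactants: 6 hydrazone of 5
Product: 7 7-iodo-6,6,8-trimethyl-1,4-dioxaspiro[4.5]dec-7-ene
Conditions: I2, 1,1,3,3-tetramethylguanidine, Et2O/THF, 0 °C → rt
Reagents that add atoms: iodine, II
Why: In the Barton vinyl iodide synthesis, oxidation to the diazo compound, iodination, loss of N2 and loss of the only available β-hydrogen give the tetrasubstituted alkenyl iodide.

Step 5
Reactants: 8 (1-ethoxycyclopropoxy)trimethylsilane
Product: 9 1-ethoxycyclopropan-1-ol
Conditions: MeOH, rt
Reagents that add atoms: none
Why: Methanolysis of the labile silyl acetal is the standard release of cyclopropanone ethyl hemiacetal.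

Step 6
Reactants: 7 7-iodo-6,6,8-trimethyl-1,4-dioxaspiro[4.5]dec-7-ene; 9 1-ethoxycyclopropan-1-ol
Product: 13 1-(6,6,8-trimethyl-1,4-dioxaspiro[4.5]dec-7-en-7-yl)cyclopropan-1-ol, via alkenyllithium 10 (not isolated), via bromomagnesium 1-ethoxycyclopropanolate 11 (not isolated), via cyclopropanone 12 (not isolated)
Conditions: 7: t-BuLi (2 equiv), Et2O, −78 °C; 9 (1.5 equiv): MeMgBr (1 equiv per 9), THF, 0 °C; mix, −78 °C → rt; H2O
Reagents that add atoms: 1-ethoxycyclopropan-1-ol (9), CCOC1(O)CC1
Why: Iodine–lithium exchange gives the ring alkenyllithium, and the magnesium salt of the hemiacetal releases the small, highly electrophilic cyclopropanone, whose 1,2-addition is a known route to 1-alkenylcyclopropanols, while pre-deprotonation with MeMgBr keeps the O–H from quenching 10.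

Step 7
Reactants: 13 1-(6,6,8-trimethyl-1,4-dioxaspiro[4.5]dec-7-en-7-yl)cyclopropan-1-ol
Product: 15 (4R,5S)-spirocyclobutanone ketal (C4-OH cis to C7=O), via (4R,5R)-epoxycyclopropanol 14 (not isolated)
Conditions: Hf(Ot-Bu)4 (10 mol %), C2-symmetric bis-hydroxamic acid from trans-1,2-diaminocyclohexane (12 mol %), cumene hydroperoxide (1.5 equiv), 4 Å MS, toluene, 0 °C → rt
Reagents that add atoms: cumene hydroperoxide, CC(C)(OO)c1ccccc1
Why: The cyclopropanol binds as an alkoxide to the Hf(IV)–bis-hydroxamate complex next to the bound hydroperoxide, so oxygen is passed to one face of the C4=C5 bond (directed asymmetric epoxidation of a tertiary allylic alcohol); the Lewis-acidic metal then opens epoxide 14 at C5 while the cyclopropane C–C bond anti to the breaking C5–O bond migrates (semipinacol ring expansion of a 1-oxiranylcyclopropanol), and both events are known reaction types. The oxirane forms by concerted syn oxygen transfer, and the cyclobutanone ring forms by a 3→4 ring enlargement through a 1,2-alkyl shift, not by an end-to-end cyclisation. C4 (R) keeps the oxygen on the face picked by the ligand and is therefore catalyst-controlled. C5 (S) follows stereospecifically, since the shift inverts the migration terminus: C8 enters anti to the oxygen, and the former carbinol carbon, now C7=O, ends cis to the C4–OH. The step needs opening at C5 rather than C4, which is secured by the donor oxygen on the carbinol carbon, C=O formation and release of oxirane strain; it also needs the cyclopropanol to survive until the epoxide exists, which is secured by a redox-inert d0 metal (no one-electron ring opening as V(V) could cause) and the absence of protic acid. The alkene is the only one present and the ketal is a spectator.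

Step 8
Reactants: 15 (4R,5S)-spirocyclobutanone ketal
Product: 16 (4R,5S)-bis-TMS compound (cyclobutenyl silyl enol ether and C4-OTMS)
Conditions: TMSOTf (2.5 equiv), Et3N (4 equiv), CH2Cl2, −78 → 0 °C
Reagents that add atoms: trimethylsilyl triflate, C[Si](C)(C)OS(=O)(=O)C(F)(F)F
Why: Under soft enolisation and silylation with silyl triflate and amine the cyclobutanone can enolise only towards its CH2 because C5 is quaternary, the tertiary alcohol is capped in the same flask, and the absence of a metal alkoxide avoids retro-aldol cleavage of the C4–C5 bond.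

Step 9
Reactants: 16 (4R,5S)-bis-TMS compound
Product: 18 (4R,5S)-methyl ester aldehyde, via acid aldehyde 17 (not isolated)
Conditions: O3, CH2Cl2/MeOH, −78 °C; Me2S, → rt; then TMSCHN2, toluene/MeOH, 0 °C
Reagents that add atoms: ozone, [O-][O+]=O; (trimethylsilyl)diazomethane, C[Si](C)(C)C=[N+]=[N-]
Why: Ozonolysis of a silyl enol ether cleaves the C7=CH bond to a silyl ester and an aldehyde (the strained, electron-rich cyclobutene is the only alkene present), methanol frees the acid, and TMSCHN2 esterifies it under neutral conditions that spare ketal, silyl ether and aldehyde.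

Step 10
Reactants: 18 (4R,5S)-methyl ester aldehyde; 19 2-bromopropene
Product: 20 (4R,5S,9R)-hydroxy ester
Conditions: CrCl2 (3 equiv), chiral oxazoline–sulfonamide ligand (3.3 equiv), Et3N (3.3 equiv), NiCl2 (cat.), THF, rt
Reagents that add atoms: 2-bromopropene (19), CC(Br)=C
Why: In this asymmetric Nozaki–Hiyama–Kishi reaction the isopropenylchromium(III) species formed through nickel catalysis adds only to the aldehyde (ester, ketal and silyl ether are inert), and the chiral ligand on chromium, not the remote quaternary C5, fixes C9 as R; any lactone formed already here is carried into step 11.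

Step 11
Reactants: 20 (4R,5S,9R)-hydroxy ester
Product: 21 (4R,5S,9R)-keto lactone with free C4-OH
Conditions: 2 M aq HCl, THF, rt
Reagents that add atoms: water, O
Why: One acid treatment performs three known reactions, namely lactonisation of the γ-hydroxy ester (5-exo-trig, helped by the quaternary C5), hydrolysis of the dioxolane and cleavage of the TMS ether, and no stereocentre is touched because the C9–O bond is not broken.

Step 12
Reactants: 21 (4R,5S,9R)-keto lactone
Product: 22 (4R,5S,9R)-γ-hydroxy enone lactone (C2=C3)
Conditions: IBX (2.5 equiv), DMSO, 70 °C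
Reagents that add atoms: none
Why: In this IBX dehydrogenation of a ketone through its enol only C2 carries α-hydrogens, so only the C2=C3 enone can form, and tertiary alcohol, lactone and 1,1-disubstituted alkene are not oxidised.

Step 13
Reactants: 22 (4R,5S,9R)-γ-hydroxy enone lactone
Product: 24 (3R,4S,5S,9R)-cis-diol keto lactone, via cyclic phenylboronate 23 (not isolated)
Conditions: PhB(OH)2 (1.5 equiv), tertiary-amine–thiourea catalyst (20 mol %), 4 Å MS, toluene, 50 °C; then 30% H2O2, aq Na2CO3, 0 °C
Reagents that add atoms: phenylboronic acid, OB(O)c1ccccc1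
Why: In this boronic-acid-tethered oxy-Michael addition, known for γ-hydroxy enones, the C4–OH forms a boronic hemiester whose amine-activated B–OH adds to C3 in a 5-exo-trig closure, so the new C3–O bond must be cis to the C4–O bond (3R), and oxidative work-up frees the diol.

Step 14
Reactants: 24 (3R,4S,5S,9R)-cis-diol keto lactone
Product: 26 C3-OTBS C4-OTMS keto lactone, via C3 mono-TBS ether 25 (not isolated)
Conditions: TBSOTf (1.1 equiv), 2,6-lutidine, CH2Cl2, −78 °C; then TMSOTf (1.5 equiv), −78 → 0 °C
Reagents that add atoms: tert-butyldimethylsilyl triflate, CC(C)(C)[Si](C)(C)OS(=O)(=O)C(F)(F)F; trimethylsilyl triflate, C[Si](C)(C)OS(=O)(=O)C(F)(F)F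
Why: In this graded silylation the secondary C3–OH takes the bulky TBS group at −78 °C and the hindered tertiary C4–OH is then capped with the small TMS group, which gives two ethers of very different lability and removes the alkoxide that could trigger retro-aldol cleavage in step 15.

Step 15
Reactants: 26 C3-OTBS C4-OTMS keto lactone
Product: 28 enol triflate lactone (C1-OTf, C1=C2), via potassium enolate 27 (not isolated)
Conditions: KHMDS (1.1 equiv), THF, −78 °C; PhNTf2, −78 → −20 °C
Reagents that add atoms: N-phenylbis(trifluoromethanesulfonimide), O=S(=O)(N(c1ccccc1)S(=O)(=O)C(F)(F)F)C(F)(F)F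
Why: In this kinetic enolate triflation C2 is the only α-CH2 (C6 is quaternary and the lactone has no α-hydrogen), and the low temperature keeps the enolate from expelling the β-silyloxy group.

Step 16
Reactants: 28 enol triflate lactone
Product: 30 hydroxy lactol (C7 anomers, free C4-OH), via TMS-protected lactol 29 (not isolated)
Conditions: DIBAL-H (1.2 equiv), CH2Cl2, −78 °C; aq Rochelle salt; then AcOH/THF/H2O, rt
Reagents that add atoms: none
Why: DIBAL-H half-reduction of a γ-lactone stops at the aluminium hemiacetal at −78 °C (enol triflate and silyl ethers are inert), dilute acetic acid then removes only the TMS ether, and both C7 anomers lead on.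

Step 17
Reactants: 30 hydroxy lactol
Product: 31 (3R,4S,5S,7S,9R)-tricyclic oxetane acetal with C1-OTf and C3-OTBS
Conditions: PPh3, DIAD, toluene (0.01 M), 0 °C → rt
Reagents that add atoms: none
Why: In this Mitsunobu-type cyclodehydration, known for closing hydroxy lactols to oxetane acetals, only the acidic lactol OH becomes an oxyphosphonium leaving group (a tertiary alcohol is not activated), C7 has no β-hydrogen on C5 so elimination is impossible, the cis C4–OH captures C7 in a 4-exo closure in a non-acidic medium that cannot reopen the product, and C7 can only adopt the cis-fused (S) configuration.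

Step 18
Reactants: 31 tricyclic oxetane acetal with C1-OTf and C3-OTBS
Product: 32 tricyclic vinyl bromide with C3-OTBS
Conditions: Ni(cod)2 (10 mol %), LiBr (2 equiv), THF/DMA, rt
Reagents that add atoms: lithium bromide, [Li+].[Br-]
Why: This nickel(0)-catalysed triflate–halide exchange of an enol triflate runs at room temperature and is placed after step 17 because the substrate then holds no allylic ester that Ni(0) could ionise, and neutral LiBr should leave acetal and silyl ether alone.

Step 19
Reactants: 32 tricyclic vinyl bromide with C3-OTBS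
Product: 33 (3R,4S,5S,7S,9R)-tricyclic allylic alcohol
Conditions: TBAF, THF, 0 °C; base-washed glassware, Et3N-deactivated silica
Reagents that add atoms: none
Why: Fluoride desilylation proceeds under basic conditions to which oxetane acetal, vinyl bromide and alkene are inert, and C3 keeps its configuration.

Step 20
Reactants: 33 (3R,4S,5S,7S,9R)-tricyclic allylic alcohol
Product: 34 target (3S,4S,5S,7S,9R)-dibromide CNP0141320.1
Conditions: CBr4, PPh3, 2,6-lutidine, CH2Cl2, −20 → 0 °C
Reagents that add atoms: carbon tetrabromide, BrC(Br)(Br)Br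
Why: In this Appel reaction the oxyphosphonium salt of the secondary allylic alcohol is displaced by bromide in an SN2 step with inversion (3R→3S, Br trans to the oxetane oxygen), SN2′ attack is disfavoured because it would build a gem-dibromide next to C6, and lutidine keeps the medium non-acidic for the acetal.

Compound list
1 | 2,2-dimethylcyclohexane-1,3-dione | CC1(C)C(=O)CCCC1=O | starting material
2 | 6,6-dimethyl-1,4-dioxaspiro[4.5]decan-7-one | CC1(C)C(=O)CCCC12OCCO2 | intermediate
3 | iodomethane | CI | starting material
4 | lithium enolate of 2 (not isolated) | [Li]OC1=CCCC2(OCCO2)C1(C)C | intermediate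
5 | (±)-6,6,8-trimethyl-1,4-dioxaspiro[4.5]decan-7-one | CC1CCC2(OCCO2)C(C)(C)C1=O | intermediate
6 | hydrazone of 5 | CC1CCC2(OCCO2)C(C)(C)C1=NN | intermediate
7 | 7-iodo-6,6,8-trimethyl-1,4-dioxaspiro[4.5]dec-7-ene | CC1=C(I)C(C)(C)C2(CC1)OCCO2 | intermediate
8 | (1-ethoxycyclopropoxy)trimethylsilane | CCOC1(CC1)O[Si](C)(C)C | starting material
9 | 1-ethoxycyclopropan-1-ol | CCOC1(O)CC1 | intermediate
10 | (6,6,8-trimethyl-1,4-dioxaspiro[4.5]dec-7-en-7-yl)lithium (not isolated) | [Li]C1=C(C)CCC2(OCCO2)C1(C)C | intermediate
11 | bromomagnesium 1-ethoxycyclopropan-1-olate (not isolated) | CCOC1(CC1)O[Mg]Br | intermediate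
12 | cyclopropanone (not isolated) | O=C1CC1 | intermediate
13 | 1-(6,6,8-trimethyl-1,4-dioxaspiro[4.5]dec-7-en-7-yl)cyclopropan-1-ol, achiral key-step precursor | OC1(CC1)C2=C(C)CCC3(OCCO3)C2(C)C | intermediate
14 | (4R,5R)-C4–C5 epoxide of 13, C5 bearing 1-hydroxycyclopropyl (not isolated) | OC1(CC1)[C@@]23O[C@]2(C)CCC4(OCCO4)C3(C)C | intermediate
15 | (4R,5S)-spirocyclobutanone: ring C1 (dioxolane)–C2H2–C3H2–C4(CH3)(OH)–C5(spiro)–C6(CH3)2, cyclobutanone C5–C7(=O)–CH2–C8H2, OH cis to C7 | O=C1CC[C@]12[C@](C)(O)CCC3(OCCO3)C2(C)C | intermediate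
16 | (4R,5S)-bis-TMS compound: 1-(trimethylsilyloxy)cyclobutene and C4-OTMS | C[Si](C)(C)OC1=CC[C@]12[C@](C)(O[Si](C)(C)C)CCC3(OCCO3)C2(C)C | intermediate
17 | (4R,5S)-acid aldehyde: C5 bears CO2H (C7) and CH2CHO (C8, C9), C4-OTMS, C1 ketal (not isolated) | OC(=O)[C@]1(CC=O)[C@](C)(O[Si](C)(C)C)CCC2(OCCO2)C1(C)C | intermediate
18 | (4R,5S)-methyl ester aldehyde | COC(=O)[C@]1(CC=O)[C@](C)(O[Si](C)(C)C)CCC2(OCCO2)C1(C)C | intermediate
19 | 2-bromopropene | CC(Br)=C | starting material
20 | (4R,5S,9R)-hydroxy ester: C8H2–C9H(OH)–C(CH3)=CH2 on C5 | COC(=O)[C@]1(C[C@@H](O)C(C)=C)[C@](C)(O[Si](C)(C)C)CCC2(OCCO2)C1(C)C | intermediate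
21 | (4R,5S,9R)-spiro γ-lactone (C5–C7(=O)–O–C9–C8), C1 ketone, free C4-OH cis to C7 | C=C(C)[C@H]1C[C@@]2(C(=O)O1)[C@](C)(O)CCC(=O)C2(C)C | intermediate
22 | (4R,5S,9R)-enone lactone, C1=O, C2=C3 | C=C(C)[C@H]1C[C@@]2(C(=O)O1)[C@](C)(O)C=CC(=O)C2(C)C | intermediate
23 | cyclic phenylboronate of 24, cis-fused at C3–C4 (not isolated) | C=C(C)[C@H]1C[C@@]2(C(=O)O1)[C@]3(C)OB(c4ccccc4)O[C@@H]3CC(=O)C2(C)C | intermediate
24 | (3R,4S,5S,9R)-keto lactone cis-3,4-diol | C=C(C)[C@H]1C[C@@]2(C(=O)O1)[C@](C)(O)[C@H](O)CC(=O)C2(C)C | intermediate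
25 | C3-OTBS ether of 24 (not isolated) | C=C(C)[C@H]1C[C@@]2(C(=O)O1)[C@](C)(O)[C@H](O[Si](C)(C)C(C)(C)C)CC(=O)C2(C)C | intermediate
26 | C3-OTBS, C4-OTMS keto lactone | C=C(C)[C@H]1C[C@@]2(C(=O)O1)[C@](C)(O[Si](C)(C)C)[C@H](O[Si](C)(C)C(C)(C)C)CC(=O)C2(C)C | intermediate
27 | potassium C1–C2 enolate of 26 (not isolated) | C=C(C)[C@H]1C[C@@]2(C(=O)O1)[C@](C)(O[Si](C)(C)C)[C@H](O[Si](C)(C)C(C)(C)C)C=C(O[K])C2(C)C | intermediate
28 | enol triflate lactone, C1-OTf, C1=C2 | C=C(C)[C@H]1C[C@@]2(C(=O)O1)[C@](C)(O[Si](C)(C)C)[C@H](O[Si](C)(C)C(C)(C)C)C=C(OS(=O)(=O)C(F)(F)F)C2(C)C | intermediate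
29 | lactol of 28, C7 anomers, C4-OTMS (not isolated) | C=C(C)[C@H]1C[C@@]2(C(O)O1)[C@](C)(O[Si](C)(C)C)[C@H](O[Si](C)(C)C(C)(C)C)C=C(OS(=O)(=O)C(F)(F)F)C2(C)C | intermediate
30 | lactol with free C4-OH, C7 anomers | C=C(C)[C@H]1C[C@@]2(C(O)O1)[C@](C)(O)[C@H](O[Si](C)(C)C(C)(C)C)C=C(OS(=O)(=O)C(F)(F)F)C2(C)C | intermediate
31 | (3R,4S,5S,7S,9R)-tricycle: oxetane C4–O–C7–C5 cis-fused to tetrahydrofuran C5–C7–O–C9–C8, C1-OTf, C3-OTBS cis to the oxetane oxygen | C=C(C)[C@H]1C[C@@]23[C@@H](O1)O[C@]2(C)[C@H](O[Si](C)(C)C(C)(C)C)C=C(OS(=O)(=O)C(F)(F)F)C3(C)C | intermediate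
32 | the same tricycle with C1-Br | C=C(C)[C@H]1C[C@@]23[C@@H](O1)O[C@]2(C)[C@H](O[Si](C)(C)C(C)(C)C)C=C(Br)C3(C)C | intermediate
33 | (3R,4S,5S,7S,9R)-tricyclic allylic alcohol, C3-OH cis to the oxetane oxygen | C=C(C)[C@H]1C[C@@]23[C@@H](O1)O[C@]2(C)[C@H](O)C=C(Br)C3(C)C | intermediate
34 | CNP0141320.1, (3S,4S,5S,7S,9R), C3-Br trans to the oxetane oxygen | C=C(C)[C@H]1C[C@@]23[C@@H](O1)O[C@]2(C)[C@@H](Br)C=C(Br)C3(C)C | target

Total step count: 20. Longest linear sequence: 19 (steps 1–4 and 6–20; step 5 is a one-step branch).

Steps most likely to fail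

Step 7. What may go wrong: weak enantiofacial discrimination, or no oxygen transfer at all, at the hindered tetrasubstituted alkene. The fallback sets out from 13 and comes back at 20. It gives up enantiocontrol in the ring expansion and regains it by separating diastereomers.
- Buffered m-CPBA (NaHCO3, CH2Cl2, 0 °C) epoxidises 13 without facial preference.
- 14 and the mirror-image epoxide F1 then rearrange stereospecifically to 15 and the mirror-image cyclobutanone F2.
- The racemate is taken through steps 8 and 9 unchanged. The mirror-image bis-silyl compound F3, the mirror-image acid aldehyde F4 and the mirror-image ester aldehyde F5 therefore accompany 16, 17 and 18.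
- The ligand-controlled coupling of step 10 makes C9 R in both series. This turns the enantiomers into 20 and the (4S,5R,9R)-hydroxy ester F6, which are separated by chromatography.

Step 17. What may go wrong: the reduced azodicarboxylate captures the activated lactol, or a Grob-type cleavage of the C4–C5 bond occurs, in place of four-ring closure. The fallback sets out from 29 and comes back at 31. It replaces dehydration of the diol by displacement of a discrete leaving group by an alkoxide, the closure used for 1,3-anhydro sugars.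
- 29 is isolated after the DIBAL-H stage, with the acid treatment omitted.
- Neutral chlorination with 1-chloro-N,N,2-trimethylpropenylamine (CH2Cl2, 0 °C) gives the C7 chloride F7.
- One equivalent of TBAF at −78 °C cleaves only the far more labile TMS ether.
- The tertiary alkoxide released next to C7 displaces chloride before the TBS ether or the enol triflate can react.

Step 13. What may go wrong: slow or reversible conjugate addition at the crowded C3, or loss of water back to the enone during the oxidative work-up. The fallback sets out from 22 and comes back at 24. The C3 oxygen is brought in as an epoxide.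
- A hydroxyl-directed Weitz–Scheffer epoxidation with t-BuOOLi (THF, −78 → −20 °C) is used. The lithium alkoxide of the C4–OH holds the peroxide on its own face and should give the cis-epoxy ketone F8.
- SmI2 (THF/MeOH, −90 °C) then cleaves the C2–O bond reductively. The C3–OH keeps its configuration.

Further compounds
F1 | step 7 | (4S,5S)-epoxycyclopropanol, enantiomer of 14 | OC1(CC1)[C@]23O[C@@]2(C)CCC4(OCCO4)C3(C)C
F2 | step 7 | (4S,5R)-spirocyclobutanone ketal, enantiomer of 15 | O=C1CC[C@@]12[C@@](C)(O)CCC3(OCCO3)C2(C)C
F3 | step 7 | (4S,5R)-bis-TMS compound, enantiomer of 16 | C[Si](C)(C)OC1=CC[C@@]12[C@@](C)(O[Si](C)(C)C)CCC3(OCCO3)C2(C)C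
F4 | step 7 | (4S,5R)-acid aldehyde, enantiomer of 17 | OC(=O)[C@@]1(CC=O)[C@@](C)(O[Si](C)(C)C)CCC2(OCCO2)C1(C)C
F5 | step 7 | (4S,5R)-methyl ester aldehyde, enantiomer of 18 | COC(=O)[C@@]1(CC=O)[C@@](C)(O[Si](C)(C)C)CCC2(OCCO2)C1(C)C
F6 | step 7 | (4S,5R,9R)-hydroxy ester, diastereomer of 20 | COC(=O)[C@@]1(C[C@@H](O)C(C)=C)[C@@](C)(O[Si](C)(C)C)CCC2(OCCO2)C1(C)C
F7 | step 17 | C7 chloride of 29 (anomers), C4-OTMS, C3-OTBS, C1-OTf | C=C(C)[C@H]1C[C@@]2(C(Cl)O1)[C@](C)(O[Si](C)(C)C)[C@H](O[Si](C)(C)C(C)(C)C)C=C(OS(=O)(=O)C(F)(F)F)C2(C)C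
F8 | step 13 | C2–C3 epoxy ketone lactone, epoxide cis to the C4-OH | C=C(C)[C@H]1C[C@@]2(C(=O)O1)[C@](C)(O)[C@@H]3O[C@@H]3C(=O)C2(C)C
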